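**Plan**

- Retrosynthesis: the C13=C14 alkene and the C15–H bond are traced back to a C13 allylic alcohol on a C14=C15 alkene. Cutting C13–C14 then gives a ring A/B aldehyde (C13) and a ring C/D alkenyl triflate (C14).
- In the aldehyde, C10–CH3 is cut back to a ketone, and O1–C2 and C6–C11 are cut together. The trans-fused oxepane (ring A: O1, C2 with two methyls, C3 carbinol, C4, C5, quaternary C6, C7) and cyclohexane (ring B: C6–C11, C10 oxygenated, C11 bearing C12–C13) are the folded form of a 2,3:6,7-bis-epoxy chain ending in a C10=C11 enol silane.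
- In the triflate, ring C is cut at C15=C16 (metathesis), C14–C15, C16–C17 and C22–C23; ring D comes from (R)-linalool by metathesis.
- Forward: geranylacetone chain → bis-epoxide → rings A and B in one cascade → C10 methyl → aldehyde; ring D → ring C → triflate; Nozaki–Hiyama–Kishi union at C13–C14; reductive alkene transposition; desilylation.
- Stereochemistry: C3, C6, C7 from Shi epoxidation (C6 inverted in the cascade), C11 from the (Z)-enol silane in a chair, C10 from equatorial methyl addition. C19 comes from (R)-linalool and is relayed to C22 (anti epoxide opening) and C18 (hydroboration from the open face). C13 is set by CBS reduction and transferred to C15 and the (E)-alkene by the suprafacial diazene rearrangement.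

Key step: step 5

Remark (numbering and assumption): atoms are numbered O1, C2–C11 (rings A and B), C12–C13 (linker), C14–C18, C22, C23 (ring C) and C18–C22 (ring D; C19 is the ring D carbinol carbon, C23 the gem-dimethyl carbon). It is assumed that the D-fructose-derived Shi ketone gives the (R)-configured epoxides and that commercial (R)-linalool of high enantiomeric purity is used; the two halves are made separately, so a minor enantiomer of either would end as a separable diastereomer after step 20.

**Route**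

Step 1
Reactants: 1 geranylacetone; 2 benzyloxyacetaldehyde
Product: 4 (7E)-1-(benzyloxy)-2-hydroxy-8,12-dimethyltrideca-7,11-dien-4-one (racemic carbinol), via lithium enolate 3 (not isolated)
Conditions: LiN(i-Pr)2 (LDA), THF, −78 °C; then 2, −78 °C; aq. NH4Cl
Reagents that add atoms: none
Why: Kinetic aldol addition: LDA removes a proton from the methyl group of the methyl ketone and the enolate adds to the reactive α-alkoxy aldehyde to form C11–C12; the new carbinol centre is not controlled because it is eliminated in step 2.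

Step 2
Reactants: 4 aldol adduct
Product: 5 (2E,7E)-1-(benzyloxy)-8,12-dimethyltrideca-2,7,11-trien-4-one
Conditions: MsCl, Et3N, CH2Cl2, 0 °C → rt
Reagents that add atoms: none
Why: Mesylation followed by E1cB elimination (completion of the aldol condensation) should give the thermodynamically favoured (E)-enone; no stereocentre remains.

Step 3
Reactants: 5 trienone
Product: 6 (2E)-1-(benzyloxy)-6-[(2R,3R)-3-{2-[(2R)-3,3-dimethyloxiran-2-yl]ethyl}-3-methyloxiran-2-yl]hex-2-en-4-one, the (3R,6R,7R)-bis-epoxy enone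
Conditions: Shi ketone (D-fructose-derived, 0.6 equiv), KHSO5 (as Oxone), K2CO3, Bu4NHSO4, MeCN–CH2(OMe)2–aq. Na2B4O7 buffer (pH 10.5), 0 °C
Reagents that add atoms: potassium peroxymonosulfate, [K+].[O-]S(=O)(=O)OO
Why: Shi asymmetric epoxidation: the chiral dioxirane epoxidises both electron-rich trisubstituted alkenes through the spiro transition state, setting 3R, 6R and 7R under catalyst control, while the electron-poor enone alkene should not react.

Step 4
Reactants: 6 bis-epoxy enone
Product: 7 {[(3Z)-1-(benzyloxy)-6-[(2R,3R)-3-{2-[(2R)-3,3-dimethyloxiran-2-yl]ethyl}-3-methyloxiran-2-yl]hex-3-en-4-yl]oxy}triethylsilane, the (3R,6R,7R)-bis-epoxy (Z)-C10=C11 triethylsilyl enol ether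
Conditions: RhCl(PPh3)3 (2 mol %), Et3SiH, THF, 50 °C
Reagents that add atoms: triethylsilane, CC[SiH](CC)CC
Why: Rhodium-catalysed 1,4-hydrosilylation of an enone with a monohydrosilane places silicon on oxygen and hydride on C12 through the s-cis enone, which should give the C10=C11 enol silane regiospecifically and with Z geometry, the epoxides being inert to these neutral conditions.

Step 5
Reactants: 7 bis-epoxy (Z)-enol silane
Product: 8 (3R,6R,7R,11R)-ring A/B ketone: trans-fused oxepane–cyclohexanone with C2 gem-dimethyl, C3 OSiEt3, C6 methyl, C10 ketone and C11 CH2CH2OBn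
Conditions: Et3SiOTf (1.1 equiv), 2,6-di-tert-butyl-4-methylpyridine, CH2Cl2, −78 °C; Et3N, aq. NaHCO3
Reagents that add atoms: triethylsilyl trifluoromethanesulfonate, CC[Si](CC)(CC)OS(=O)(=O)C(F)(F)F
Why: Et3SiOTf silylates the oxygen of the terminal 2,3-epoxide; the oxygen of the 6,7-epoxide then attacks tertiary C2 with inversion to give a bicyclic epoxonium ion, C11 of the enol silane opens this ion at tertiary C6 anti to the departing oxygen, and the resulting silyloxocarbenium ion hands its Et3Si group to triflate, leaving the C10 ketone and the O3 silyl ether. The closest known reaction type is the silyl triflate-promoted tandem oxacyclisation–carbacyclisation of 1,5-diepoxides terminated by an enol silane. Ring A closes in a 7-endo mode (the oxygen on C7 to C2, endo opening of the 2,3-epoxide) and ring B in a 6-endo mode (C11 to C6, endo opening of the epoxonium ion) through a chair. C6 is set by inversion at the epoxide carbon, so the trans epoxide becomes the trans ring fusion while C7 and C3 keep their Shi configurations, and C11 is set by the Z geometry of the enol silane, which places C12 equatorial in the chair. The step needs endo rather than exo opening at both epoxides and activation of the terminal epoxide before the enol silane attacks the 6,7-epoxide directly; the tertiary, cation-stabilising character of C2 and C6, the more exposed terminal epoxide, the low temperature and the hindered base (no protic acid) should secure this, and matching the silyl group of the promoter to that of the enol ether gives a single C3 silyl ether.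

Step 6
Reactants: 8 ring A/B ketone
Product: 9 (3R,6R,7R,10S,11R)-tertiary alcohol: as 8 with C10 bearing an equatorial methyl and an axial hydroxyl
Conditions: MeMgBr, CeCl3, THF, −78 → 0 °C
Reagents that add atoms: methylmagnesium bromide, C[Mg]Br
Why: Organocerium 1,2-addition to a hindered, enolisable ketone: methyl should enter along the equatorial path because the axial path is blocked by the syn-axial C6 methyl group, giving the axial C10 hydroxyl (10S) cis to the equatorial C11 side chain.

Step 7
Reactants: 9 tertiary alcohol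
Product: 10 (3R,6R,7R,10S,11R)-3,10-bis(triethylsilyl) ether with the C13 benzyl ether
Conditions: Et3SiOTf, 2,6-lutidine, CH2Cl2, 0 °C → rt
Reagents that add atoms: triethylsilyl trifluoromethanesulfonate, CC[Si](CC)(CC)OS(=O)(=O)C(F)(F)F
Why: Silylation of a hindered tertiary alcohol with a silyl triflate and 2,6-lutidine; the ether prevents lactol formation at C13 and tetrahydrofuran formation between O10 and C13 in step 23.

Step 8
Reactants: 10 bis-silyl benzyl ether
Product: 11 (3R,6R,7R,10S,11R)-C13 primary alcohol (C11–CH2–CH2OH), O3 and O10 as triethylsilyl ethers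
Conditions: H2 (1 atm), Pd(OH)2/C, EtOAc, rt
Reagents that add atoms: none
Why: Hydrogenolysis of the benzyl ether in a non-protic solvent should leave the triethylsilyl ethers intact; no alkene is present at this stage.

Step 9
Reactants: 11 primary alcohol
Product: 12 (3R,6R,7R,10S,11R)-C13 aldehyde (C11–CH2–CHO), O3 and O10 as triethylsilyl ethers
Conditions: Dess–Martin periodinane, NaHCO3, CH2Cl2, 0 °C → rt
Reagents that add atoms: none
Why: Dess–Martin oxidation under buffered conditions gives the aldehyde without touching the silyl ethers; C11 is β to the new carbonyl and cannot epimerise.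

Step 10
Reactants: 13 (R)-(−)-linalool
Product: 14 (1R)-1-methylcyclopent-2-en-1-ol
Conditions: second-generation Grubbs catalyst (1 mol %), CH2Cl2, 40 °C
Reagents that add atoms: none
Why: Ring-closing metathesis of the 1,6-diene closes ring D with loss of isobutene; the tertiary carbinol centre of (R)-linalool is carried through unchanged as C19.

Step 11
Reactants: 14 cyclopentenol
Product: 15 (1S,2R,5S)-2-methyl-6-oxabicyclo[3.1.0]hexan-2-ol (epoxide cis to the hydroxyl)
Conditions: VO(acac)2 (2 mol %), t-BuOOH, CH2Cl2, 0 °C → rt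
Reagents that add atoms: tert-butyl hydroperoxide, CC(C)(C)OO
Why: Hydroxyl-directed epoxidation delivers oxygen to the alkene face cis to the tertiary hydroxyl, fixing the epoxide carbons (later C18 and C22) relative to C19.

Step 12
Reactants: 15 epoxy alcohol
Product: 16 2-[(1S,2S,3R)-2,3-dihydroxy-3-methylcyclopentyl]-2-methylpropanenitrile
Conditions: i-PrCN, LiN(i-Pr)2 (LDA, excess), THF, −78 °C; then 15, DMPU, −78 → 50 °C; aq. NH4Cl
Reagents that add atoms: isobutyronitrile, CC(C)C#N
Why: SN2 opening of the epoxide by the lithiated nitrile at the carbon remote from the fully substituted, alkoxide-bearing C19 occurs with inversion, which forms C22–C23 trans to the neighbouring oxygen and cis to the C19 methyl group.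

Step 13
Reactants: 16 diol nitrile
Product: 17 2-[(1S,3R)-3-hydroxy-3-methyl-2-oxocyclopentyl]-2-methylpropanenitrile
Conditions: IBX, EtOAc, 75 °C
Reagents that add atoms: none
Why: IBX oxidises the secondary alcohol of a 1,2-diol to the α-hydroxy ketone without glycol cleavage and, being neutral, should not epimerise C22 next to the new carbonyl.

Step 14
Reactants: 17 α-hydroxy ketone
Product: 18 2-methyl-2-[(1S,3R)-3-methyl-2-oxo-3-(triethylsilyloxy)cyclopentyl]propanenitrile
Conditions: Et3SiOTf, 2,6-lutidine, CH2Cl2, −78 → 0 °C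
Reagents that add atoms: triethylsilyl trifluoromethanesulfonate, CC[Si](CC)(CC)OS(=O)(=O)C(F)(F)F
Why: Silylation of the tertiary alcohol with a silyl triflate protects O19 for the organometallic steps and the later enolate triflation.

Step 15
Reactants: 18 silyloxy ketone
Product: 19 2-methyl-2-[(1S,3R)-3-methyl-2-methylidene-3-(triethylsilyloxy)cyclopentyl]propanenitrile
Conditions: Zn, CH2Br2, TiCl4, THF–CH2Cl2, 0 °C → rt
Reagents that add atoms: dibromomethane, BrCBr
Why: Lombardo methylenation converts hindered, enolisable ketones into methylene compounds under non-basic conditions, so C22 should keep its configuration and the nitrile should be untouched.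

Step 16
Reactants: 19 methylene nitrile
Product: 21 2-methyl-2-[(1R,2R,3R)-3-methyl-2-(prop-2-en-1-yl)-3-(triethylsilyloxy)cyclopentyl]propanenitrile, via alkylborane 20 (not isolated)
Conditions: 9-BBN, THF, rt → 50 °C; then vinyl bromide, PdCl2(dppf) (5 mol %), K3PO4, DMF–H2O, rt
Reagents that add atoms: vinyl bromide, C=CBr
Why: Hydroboration puts boron on the terminal carbon and hydrogen on C18 from the face opposite the C19 methyl and the bulky C23 group, which sets C18 with all three carbon substituents cis, and the B-alkyl Suzuki–Miyaura coupling turns the borane into the allyl group (C16–C17 bond).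

Step 17
Reactants: 21 allyl nitrile
Product: 23 2,4-dimethyl-4-[(1R,2R,3R)-3-methyl-2-(prop-2-en-1-yl)-3-(triethylsilyloxy)cyclopentyl]pent-1-en-3-one, via ketimine 22 (not isolated)
Conditions: isopropenylmagnesium bromide, CuBr·SMe2 (5 mol %), THF, 60 °C; then 10 % aq. citric acid, rt
Reagents that add atoms: isopropenylmagnesium bromide, CC(=C)[Mg]Br; water, O
Why: Copper-catalysed addition of a Grignard reagent to a hindered tertiary nitrile stops at the metallo-ketimine, and mild acid hydrolysis should give the isopropenyl ketone (C14 carbonyl, C14–C15 bond) without cleaving the tertiary silyl ether.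

Step 18
Reactants: 23 dienone
Product: 24 (3R,3aR,8aR)-3,6,8,8-tetramethyl-3-(triethylsilyloxy)-1,2,3,3a,4,8a-hexahydroazulen-7(8H)-one, the cis-fused ring C/D enone (C14 ketone, C15=C16)
Conditions: second-generation Hoveyda–Grubbs catalyst (5 mol %), toluene, 80 °C
Reagents that add atoms: none
Why: Ring-closing metathesis between the allyl group and the 1,1-disubstituted enone alkene, helped by their cis arrangement on ring D and by the gem-dimethyl group, should close the seven-membered ring C with loss of ethene.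

Step 19
Reactants: 24 ring C/D enone
Product: 26 (3R,3aR,8aR)-3,6,8,8-tetramethyl-3-(triethylsilyloxy)-1,2,3,3a,4,5,8,8a-octahydroazulen-7-yl trifluoromethanesulfonate, via lithium enolate 25 (not isolated)
Conditions: LiBH(s-Bu)3 (L-Selectride), THF, −78 °C; then Comins' reagent, −78 → 0 °C
Reagents that add atoms: N-(5-chloropyridin-2-yl)bis(trifluoromethanesulfonyl)imide (Comins' reagent), FC(F)(F)S(=O)(=O)N(c1ccc(Cl)cn1)S(=O)(=O)C(F)(F)F
Why: Conjugate reduction of the enone (carbonyl attack is blocked by the neighbouring quaternary C23) generates the C14–C15 enolate regiospecifically, and O-triflation gives the tetrasubstituted alkenyl triflate.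

Step 20
Reactants: 12 ring A/B aldehyde; 26 ring C/D alkenyl triflate
Product: 27 C13 allylic alcohol (both C13 epimers): C13(OH) bonded to C12 and to C14 of the C14=C15 alkene, O3, O10 and O19 as triethylsilyl ethers
Conditions: CrCl2 (6 equiv), NiCl2 (2 mol %), DMF, rt
Reagents that add atoms: none
Why: Nozaki–Hiyama–Kishi coupling: zerovalent nickel inserts into the alkenyl C–OTf bond, transmetalation gives an alkenylchromium species that adds chemoselectively to the aldehyde to form C13–C14; the C13 configuration is not controlled here and is erased in step 21.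

Step 21
Reactants: 27 allylic alcohols
Product: 28 C13 enone (C13 ketone on the C14=C15 alkene), tris(triethylsilyl) ether
Conditions: Dess–Martin periodinane, NaHCO3, CH2Cl2, 0 °C → rt
Reagents that add atoms: none
Why: Dess–Martin oxidation of the secondary allylic alcohols converges both C13 epimers to one ketone.

Step 22
Reactants: 28 enone
Product: 29 (13R)-allylic alcohol, tris(triethylsilyl) ether
Conditions: (S)-2-methyl-CBS-oxazaborolidine (1 equiv), catecholborane, toluene, −78 → −40 °C; MeOH
Reagents that add atoms: none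
Why: Corey–Bakshi–Shibata reduction: the oxazaborolidine binds the ketone anti to the bulky tetrasubstituted alkenyl group and hydride is delivered to one carbonyl face, which should give the (13R)-alcohol under reagent control.

Step 23
Reactants: 29 (13R)-allylic alcohol
Product: 33 3,10,19-tris(triethylsilyl) ether of the target, via hydrazone adduct 30 (not isolated), via sulfonylhydrazine 31 (not isolated), via allylic diazene 32 (not isolated)
Conditions: N-isopropylidene-N′-(2-nitrobenzenesulfonyl)hydrazine (IPNBSH), PPh3, DEAD, THF, 0 → 23 °C; then CF3CH2OH–H2O (1:1), 23 °C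
Reagents that add atoms: none
Why: Reductive 1,3-transposition of an allylic alcohol: Mitsunobu displacement by the sulfonyl hydrazone inverts C13, hydrolysis and loss of sulfinic acid give the (13S)-monoalkyl diazene, and its suprafacial retro-ene loss of N2 delivers hydrogen to the C15 face on which nitrogen sits (15R) while the C12 chain turns away from the quaternary C23 to give the (E)-C13=C14 alkene.

Step 24
Reactants: 33 tris-silyl ether
Product: 34 CNP0167890.2, (3R,6R,7R,10S,11R,13E,15R,18R,19R,22R)
Conditions: Bu4NF (TBAF), THF, 50 °C; aq. NH4Cl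
Reagents that add atoms: none
Why: Fluoride-mediated cleavage of the three triethylsilyl ethers under non-ionising conditions should release the triol without affecting the exocyclic alkene or the tertiary carbinols.

**Compound list**

1 | geranylacetone, (5E)-6,10-dimethylundeca-5,9-dien-2-one | CC(=O)CC/C=C(\C)CCC=C(C)C | starting material
2 | benzyloxyacetaldehyde | O=CCOCc1ccccc1 | starting material
3 | lithium enolate of 1 (kinetic, methyl side) | [Li+].[O-]C(=C)CC/C=C(\C)CCC=C(C)C | intermediate
4 | (7E)-1-(benzyloxy)-2-hydroxy-8,12-dimethyltrideca-7,11-dien-4-one (racemic carbinol) | CC(C)=CCC/C(C)=C/CCC(=O)CC(O)COCc1ccccc1 | intermediate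
5 | (2E,7E)-1-(benzyloxy)-8,12-dimethyltrideca-2,7,11-trien-4-one | CC(C)=CCC/C(C)=C/CCC(=O)/C=C/COCc1ccccc1 | intermediate
6 | (3R,6R,7R)-bis-epoxy enone | CC1(C)O[C@@H]1CC[C@@]2(C)O[C@@H]2CCC(=O)/C=C/COCc1ccccc1 | intermediate
7 | (3R,6R,7R)-bis-epoxy (Z)-triethylsilyl enol ether | CC1(C)O[C@@H]1CC[C@@]2(C)O[C@@H]2CC/C(O[Si](CC)(CC)CC)=C/CCOCc1ccccc1 | intermediate
8 | (3R,6R,7R,11R)-ring A/B ketone, C3 triethylsilyl ether, C13 benzyl ether | c1ccccc1COCC[C@@H]2[C@@]3(C)CC[C@@H](O[Si](CC)(CC)CC)C(C)(C)O[C@@H]3CCC2=O | intermediate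
9 | (3R,6R,7R,10S,11R)-C10 tertiary alcohol | c1ccccc1COCC[C@@H]2[C@@]3(C)CC[C@@H](O[Si](CC)(CC)CC)C(C)(C)O[C@@H]3CC[C@]2(C)O | intermediate
10 | 3,10-bis(triethylsilyl) ether, C13 benzyl ether | c1ccccc1COCC[C@@H]2[C@@]3(C)CC[C@@H](O[Si](CC)(CC)CC)C(C)(C)O[C@@H]3CC[C@]2(C)O[Si](CC)(CC)CC | intermediate
11 | C13 primary alcohol, 3,10-bis(triethylsilyl) ether | OCC[C@@H]1[C@@]2(C)CC[C@@H](O[Si](CC)(CC)CC)C(C)(C)O[C@@H]2CC[C@]1(C)O[Si](CC)(CC)CC | intermediate
12 | C13 aldehyde, 3,10-bis(triethylsilyl) ether | O=CC[C@@H]1[C@@]2(C)CC[C@@H](O[Si](CC)(CC)CC)C(C)(C)O[C@@H]2CC[C@]1(C)O[Si](CC)(CC)CC | intermediate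
13 | (R)-(−)-linalool, (3R)-3,7-dimethylocta-1,6-dien-3-ol | C=C[C@](C)(O)CCC=C(C)C | starting material
14 | (1R)-1-methylcyclopent-2-en-1-ol | C[C@]1(O)C=CCC1 | intermediate
15 | (1S,2R,5S)-2-methyl-6-oxabicyclo[3.1.0]hexan-2-ol | C[C@@]1(O)CC[C@@H]2O[C@H]12 | intermediate
16 | 2-[(1S,2S,3R)-2,3-dihydroxy-3-methylcyclopentyl]-2-methylpropanenitrile | C[C@@]1(O)CC[C@@H](C(C)(C)C#N)[C@@H]1O | intermediate
17 | 2-[(1S,3R)-3-hydroxy-3-methyl-2-oxocyclopentyl]-2-methylpropanenitrile | C[C@@]1(O)CC[C@@H](C(C)(C)C#N)C1=O | intermediate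
18 | 2-methyl-2-[(1S,3R)-3-methyl-2-oxo-3-(triethylsilyloxy)cyclopentyl]propanenitrile | C[C@@]1(O[Si](CC)(CC)CC)CC[C@@H](C(C)(C)C#N)C1=O | intermediate
19 | 2-methyl-2-[(1S,3R)-3-methyl-2-methylidene-3-(triethylsilyloxy)cyclopentyl]propanenitrile | C[C@@]1(O[Si](CC)(CC)CC)CC[C@@H](C(C)(C)C#N)C1=C | intermediate
20 | B-alkyl-9-BBN adduct of 19 (boron on the new CH2, C17) | C[C@@]1(O[Si](CC)(CC)CC)CC[C@@H](C(C)(C)C#N)[C@H]1CB2C3CCCC2CCC3 | intermediate
21 | 2-methyl-2-[(1R,2R,3R)-3-methyl-2-(prop-2-en-1-yl)-3-(triethylsilyloxy)cyclopentyl]propanenitrile | C[C@@]1(O[Si](CC)(CC)CC)CC[C@@H](C(C)(C)C#N)[C@H]1CC=C | intermediate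
22 | N-unsubstituted ketimine of 23 (magnesium salt before work-up) | C[C@@]1(O[Si](CC)(CC)CC)CC[C@@H](C(C)(C)C(=N)C(C)=C)[C@H]1CC=C | intermediate
23 | 2,4-dimethyl-4-[(1R,2R,3R)-3-methyl-2-(prop-2-en-1-yl)-3-(triethylsilyloxy)cyclopentyl]pent-1-en-3-one | C[C@@]1(O[Si](CC)(CC)CC)CC[C@@H](C(C)(C)C(=O)C(C)=C)[C@H]1CC=C | intermediate
24 | (3R,3aR,8aR)-3,6,8,8-tetramethyl-3-(triethylsilyloxy)-1,2,3,3a,4,8a-hexahydroazulen-7(8H)-one | C[C@@]1(O[Si](CC)(CC)CC)CC[C@@H]2[C@H]1CC=C(C)C(=O)C2(C)C | intermediate
25 | lithium C14–C15 enolate of the ring C/D ketone | CC1=C([O-])C(C)(C)[C@@H]2CC[C@@](C)(O[Si](CC)(CC)CC)[C@@H]2CC1.[Li+] | intermediate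
26 | (3R,3aR,8aR)-3,6,8,8-tetramethyl-3-(triethylsilyloxy)-1,2,3,3a,4,5,8,8a-octahydroazulen-7-yl trifluoromethanesulfonate | CC1=C(OS(=O)(=O)C(F)(F)F)C(C)(C)[C@@H]2CC[C@@](C)(O[Si](CC)(CC)CC)[C@@H]2CC1 | intermediate
27 | C13 allylic alcohol (both C13 epimers), tris(triethylsilyl) ether | CC1=C(C(O)C[C@@H]3[C@@]4(C)CC[C@@H](O[Si](CC)(CC)CC)C(C)(C)O[C@@H]4CC[C@]3(C)O[Si](CC)(CC)CC)C(C)(C)[C@@H]2CC[C@@](C)(O[Si](CC)(CC)CC)[C@@H]2CC1 | intermediate
28 | C13 enone, tris(triethylsilyl) ether | CC1=C(C(=O)C[C@@H]3[C@@]4(C)CC[C@@H](O[Si](CC)(CC)CC)C(C)(C)O[C@@H]4CC[C@]3(C)O[Si](CC)(CC)CC)C(C)(C)[C@@H]2CC[C@@](C)(O[Si](CC)(CC)CC)[C@@H]2CC1 | intermediate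
29 | (13R)-allylic alcohol, tris(triethylsilyl) ether | CC1=C([C@H](O)C[C@@H]3[C@@]4(C)CC[C@@H](O[Si](CC)(CC)CC)C(C)(C)O[C@@H]4CC[C@]3(C)O[Si](CC)(CC)CC)C(C)(C)[C@@H]2CC[C@@](C)(O[Si](CC)(CC)CC)[C@@H]2CC1 | intermediate
30 | (13S)-N-alkyl-N-(2-nitrobenzenesulfonyl) acetone hydrazone | CC1=C([C@@H](N(N=C(C)C)S(=O)(=O)c5ccccc5[N+](=O)[O-])C[C@@H]3[C@@]4(C)CC[C@@H](O[Si](CC)(CC)CC)C(C)(C)O[C@@H]4CC[C@]3(C)O[Si](CC)(CC)CC)C(C)(C)[C@@H]2CC[C@@](C)(O[Si](CC)(CC)CC)[C@@H]2CC1 | intermediate
31 | (13S)-N-alkyl-N-(2-nitrobenzenesulfonyl)hydrazine | CC1=C([C@@H](N(N)S(=O)(=O)c5ccccc5[N+](=O)[O-])C[C@@H]3[C@@]4(C)CC[C@@H](O[Si](CC)(CC)CC)C(C)(C)O[C@@H]4CC[C@]3(C)O[Si](CC)(CC)CC)C(C)(C)[C@@H]2CC[C@@](C)(O[Si](CC)(CC)CC)[C@@H]2CC1 | intermediate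
32 | (13S)-allylic diazene | CC1=C([C@@H](N=N)C[C@@H]3[C@@]4(C)CC[C@@H](O[Si](CC)(CC)CC)C(C)(C)O[C@@H]4CC[C@]3(C)O[Si](CC)(CC)CC)C(C)(C)[C@@H]2CC[C@@](C)(O[Si](CC)(CC)CC)[C@@H]2CC1 | intermediate
33 | 3,10,19-tris(triethylsilyl) ether of the target | C[C@@H]1CC[C@@H]2[C@@H](CC[C@@]2(C)O[Si](CC)(CC)CC)C(C)(C)/C1=C/C[C@@H]1[C@@]2(C)CC[C@@H](O[Si](CC)(CC)CC)C(C)(C)O[C@@H]2CC[C@]1(C)O[Si](CC)(CC)CC | intermediate
34 | CNP0167890.2 | C[C@@H]1CC[C@@H]2[C@@H](CC[C@@]2(C)O)C(C)(C)/C1=C/C[C@@H]1[C@@]2(C)CC[C@@H](O)C(C)(C)O[C@@H]2CC[C@]1(C)O | target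

**Step count**

Total: 24 steps. Longest linear sequence: 15 steps (13 → 34, steps 10–24); the ring A/B branch is 9 steps to aldehyde 12 and 14 steps to the target.

**Steps most likely to fail**

1. Step 5. The enol silane may attack the silyl-activated 6,7-epoxide before the oxygen bridge has formed, so that the cascade stops after ring B, or the epoxonium ion may open in the exo sense. The fallback sets out from enol silane 7 and returns at ketone 8; it replaces the terminator by a less nucleophilic allylsilane, so that the epoxonium ion has time to form. CsF and PhNTf2 would convert 7 with retention of geometry into the (Z)-enol triflate F1. Kumada coupling with Me3SiCH2MgCl and Pd(PPh3)4 would give the (Z)-allylsilane F2. BF3·OEt2 in CH2Cl2 at −78 °C would then trigger the same two ring closures, ended by loss of the silyl group, to give the C10-methylene bicyclic alcohol F3. Silylation (Et3SiOTf, 2,6-lutidine) to the triethylsilyl ether F4 and Lemieux–Johnson cleavage (OsO4 cat., NaIO4) of the exocyclic alkene would deliver 8.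

2. Step 23. The Mitsunobu displacement at the hindered, ionisable allylic carbinol may be slow or may run through an allyl cation (scrambling, elimination to a diene), which would erode the transfer of configuration from C13 to C15. The fallback sets out from enone 28 and returns at 33; it needs no displacement at C13. Condensation with TsNHNH2 would give the tosylhydrazone F5. Catecholborane would reduce its C=N bond to the tosylhydrazine F6 (both C13 epimers), and warming with NaOAc·3H2O would eliminate sulfinate to diazene 32 and its (13R)-epimer F7, which lose N2 as in step 23. Because C13 is then no longer set by a reagent, 33 would be accompanied by its C15 epimer F8 and would have to be separated from it.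

3. Step 20. Insertion and transmetalation at the tetrasubstituted alkenyl triflate next to a quaternary carbon may be too slow, so that reduction of the triflate or reductive dimerisation of the aldehyde takes over. The fallback sets out from enone 24 and returns at 27; it uses an alkenyllithium instead. Conjugate reduction (LiBH(s-Bu)3, protic work-up) would give the saturated ketone F9 and hydrazine hydrate the hydrazone F10. Iodine and tetramethylguanidine (Barton vinyl iodide synthesis) would give the alkenyl iodide F11, C15 being the only enolisable side. Iodine–lithium exchange with t-BuLi would give the alkenyllithium F12, which adds to aldehyde 12 to give 27.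

**Further compounds**

F1 | step 5 | (3R,6R,7R)-bis-epoxy (Z)-C10=C11 enol triflate | CC1(C)O[C@@H]1CC[C@@]2(C)O[C@@H]2CC/C(OS(=O)(=O)C(F)(F)F)=C/CCOCc1ccccc1
F2 | step 5 | (3R,6R,7R)-bis-epoxy (Z)-allylsilane (C10 bearing CH2SiMe3) | CC1(C)O[C@@H]1CC[C@@]2(C)O[C@@H]2CC/C(C[Si](C)(C)C)=C/CCOCc1ccccc1
F3 | step 5 | (3R,6R,7R,11S)-ring A/B C10-methylene alcohol (C3 hydroxyl, C13 benzyl ether) | c1ccccc1COCC[C@@H]2[C@@]3(C)CC[C@@H](O)C(C)(C)O[C@@H]3CCC2=C
F4 | step 5 | C3 triethylsilyl ether of F3 | c1ccccc1COCC[C@@H]2[C@@]3(C)CC[C@@H](O[Si](CC)(CC)CC)C(C)(C)O[C@@H]3CCC2=C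
F5 | step 23 | C13 tosylhydrazone of enone 28 | CC1=C(C(=NNS(=O)(=O)c5ccc(C)cc5)C[C@@H]3[C@@]4(C)CC[C@@H](O[Si](CC)(CC)CC)C(C)(C)O[C@@H]4CC[C@]3(C)O[Si](CC)(CC)CC)C(C)(C)[C@@H]2CC[C@@](C)(O[Si](CC)(CC)CC)[C@@H]2CC1
F6 | step 23 | C13 tosylhydrazine (both C13 epimers) | CC1=C(C(NNS(=O)(=O)c5ccc(C)cc5)C[C@@H]3[C@@]4(C)CC[C@@H](O[Si](CC)(CC)CC)C(C)(C)O[C@@H]4CC[C@]3(C)O[Si](CC)(CC)CC)C(C)(C)[C@@H]2CC[C@@](C)(O[Si](CC)(CC)CC)[C@@H]2CC1
F7 | step 23 | (13R)-allylic diazene | CC1=C([C@H](N=N)C[C@@H]3[C@@]4(C)CC[C@@H](O[Si](CC)(CC)CC)C(C)(C)O[C@@H]4CC[C@]3(C)O[Si](CC)(CC)CC)C(C)(C)[C@@H]2CC[C@@](C)(O[Si](CC)(CC)CC)[C@@H]2CC1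
F8 | step 23 | C15 epimer of 33 | C[C@H]1CC[C@@H]2[C@@H](CC[C@@]2(C)O[Si](CC)(CC)CC)C(C)(C)/C1=C/C[C@@H]1[C@@]2(C)CC[C@@H](O[Si](CC)(CC)CC)C(C)(C)O[C@@H]2CC[C@]1(C)O[Si](CC)(CC)CC
F9 | step 20 | saturated ring C/D ketone (C15 epimers) | C[C@@]1(O[Si](CC)(CC)CC)CC[C@@H]2[C@H]1CCC(C)C(=O)C2(C)C
F10 | step 20 | hydrazone of F9 | C[C@@]1(O[Si](CC)(CC)CC)CC[C@@H]2[C@H]1CCC(C)C(=NN)C2(C)C
F11 | step 20 | ring C/D C14 alkenyl iodide | CC1=C(I)C(C)(C)[C@@H]2CC[C@@](C)(O[Si](CC)(CC)CC)[C@@H]2CC1
F12 | step 20 | ring C/D C14 alkenyllithium | CC1=C([Li])C(C)(C)[C@@H]2CC[C@@](C)(O[Si](CC)(CC)CC)[C@@H]2CC1
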